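Everything rests on closing the dihydropyran fused to ring A (O5–CMe2–CH2–CH2–C6, isoflavone numbering) at its CH2–CH2 bond by ring-closing metathesis. The step exploits the phloroglucinol symmetry of ring A: the precursor acetophenone carries 1,1-dimethylallyl ethers on both oxygens ortho to the acetyl (future O5 and O1) and a vinyl group at future C6. Only the O5 ether has a vinyl neighbour and cyclises; in the same flask the other ether undergoes Claisen rearrangement to the single free ring carbon, giving the C8 prenyl group and the phenol for chromone formation. Hydrogenation, iodochromone formation, Suzuki coupling with a ring B chroman boronate, oxidative furan closure and deprotection follow.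

Key step: step 5

Remark: the target has no stereocentre; locants in the text follow isoflavone numbering (O1, C4=O, rings A and B, primed locants for ring B) unless a systematic name is given.

Step 1
Reactants: 1 1-(2,4,6-trihydroxyphenyl)ethanone
Product: 2 1-[2,6-dihydroxy-4-(methoxymethoxy)phenyl]ethanone
Conditions: MOMCl (1.05 equiv), i-Pr2NEt, CH2Cl2, 0 °C
Reagents that add atoms: chloromethyl methyl ether, COCCl
Why: O-alkylation (MOM protection) should occur at the only hydroxyl that is not hydrogen-bonded to the acetyl group, which is also the most acidic one, so the two chelated ortho hydroxyls stay free.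

Step 2
Reactants: 2 1-[2,6-dihydroxy-4-(methoxymethoxy)phenyl]ethanone
Product: 3 1-[2,6-dihydroxy-3-iodo-4-(methoxymethoxy)phenyl]ethanone
Conditions: NIS (1.0 equiv), DMF, −20 °C → 0 °C
Reagents that add atoms: N-iodosuccinimide, O=C1CCC(=O)N1I
Why: Electrophilic aromatic iodination of the activated phloroglucinol ring, whose two free positions are equivalent by symmetry, so one equivalent of reagent should give a single mono-iodide.

Step 3
Reactants: 3 1-[2,6-dihydroxy-3-iodo-4-(methoxymethoxy)phenyl]ethanone
Product: 4 1-[3-ethenyl-2,6-dihydroxy-4-(methoxymethoxy)phenyl]ethanone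
Conditions: vinylboronic acid pinacol ester, PdCl2(dppf), K2CO3, 1,4-dioxane–H2O, 80 °C
Reagents that add atoms: 4,4,5,5-tetramethyl-2-vinyl-1,3,2-dioxaborolane, C=CB1OC(C)(C)C(C)(C)O1
Why: Suzuki–Miyaura coupling of the aryl iodide with a vinylboronate, placed before the allyl ethers are made so that zerovalent palladium never meets an allyl aryl ether or an alkene poised for Heck cyclisation.

Step 4
Reactants: 4 1-[3-ethenyl-2,6-dihydroxy-4-(methoxymethoxy)phenyl]ethanone
Product: 5 1-[3-ethenyl-4-(methoxymethoxy)-2,6-bis(2-methylbut-3-en-2-yloxy)phenyl]ethanone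
Conditions: tert-butyl 2-methylbut-3-en-2-yl carbonate (4 equiv), Pd(PPh3)4 (10 mol %), THF, 0 °C → rt
Reagents that add atoms: tert-butyl 2-methylbut-3-en-2-yl carbonate, CC(C)(C)OC(=O)OC(C)(C)C=C
Why: Decarboxylative Tsuji–Trost O-allylation, in which each phenoxide should attack the more substituted terminus of the 1,1-dimethylallyl palladium cation under kinetic control to give the branched tertiary ethers on both ortho oxygens.

Step 5
Reactants: 5 1-[3-ethenyl-4-(methoxymethoxy)-2,6-bis(2-methylbut-3-en-2-yloxy)phenyl]ethanone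
Product: 7 1-[7-hydroxy-5-(methoxymethoxy)-2,2-dimethyl-6-(3-methylbut-2-en-1-yl)-2H-chromen-8-yl]ethanone, via chromene allyl ether 6 (not isolated)
Conditions: second-generation Grubbs catalyst RuCl2(=CHPh)(H2IMes)(PCy3) (5 mol %), 1,4-benzoquinone (10 mol %), toluene (0.01 M), 50 °C; then 120 °C (sealed tube)
Reagents that add atoms: none
Why: The ruthenium alkylidene engages one terminal alkene, and [2+2] cycloaddition and cycloreversion with the alkene six atoms away expel ethene and form the C3=C4 bond of a 2,2-dimethyl-2H-chromene, the ether oxygen and the CMe2 centre being already in place. The closest known reaction type is ring-closing metathesis of allyl 2-vinylaryl ethers to 2H-chromenes, and the geminal methyl groups should favour cyclisation of this hindered diene. One ring is closed, the six-membered pyran, by metathesis between the styrene carbon and the vinyl carbon attached to CMe2; no stereocentre is formed and the new cis double bond is saturated in step 6. The step needs regioselectivity between two chemically equivalent tertiary allyl ethers, and the substrate secures it because only the ether at C2 of the acetophenone has the vinyl group on its ortho carbon, whereas the ether at C6 has no alkene within reach. On heating, this spectator ether should undergo [3,3] aromatic Claisen rearrangement to C5, its only free ortho carbon (the other carries the acetyl group), which installs the prenyl group and unveils the hydrogen-bonded phenol; benzoquinone is present to suppress ruthenium hydride isomerisation during the thermal stage.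

Step 6
Reactants: 7 1-[7-hydroxy-5-(methoxymethoxy)-2,2-dimethyl-6-(3-methylbut-2-en-1-yl)-2H-chromen-8-yl]ethanone
Product: 8 1-[7-hydroxy-5-(methoxymethoxy)-2,2-dimethyl-6-(3-methylbut-2-en-1-yl)-3,4-dihydro-2H-chromen-8-yl]ethanone
Conditions: H2 (1 atm), RhCl(PPh3)3 (10 mol %), benzene–EtOH, rt
Reagents that add atoms: none
Why: Homogeneous hydrogenation with RhCl(PPh3)3 should reduce the cis-disubstituted, arene-conjugated chromene double bond much faster than the trisubstituted prenyl alkene and should leave the ketone and the MOM ether untouched.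

Step 7
Reactants: 8 1-[7-hydroxy-5-(methoxymethoxy)-2,2-dimethyl-6-(3-methylbut-2-en-1-yl)-3,4-dihydro-2H-chromen-8-yl]ethanone
Product: 10 3-iodo-7-(methoxymethoxy)-8-(3-methylbut-2-en-1-yl)chromen-4-one carrying a 2,2-dimethyl-3,4-dihydro-2H-pyran ring fused at O5/C6, via enaminone 9 (not isolated)
Conditions: Me2NCH(OMe)2, toluene, 90 °C; then I2, CHCl3, rt
Reagents that add atoms: N,N-dimethylformamide dimethyl acetal, CN(C)C(OC)OC; iodine, II
Why: Enaminone formation at the methyl ketone followed by iodine-triggered cyclisation, in which iodination of the enaminone α-carbon, attack of the chelated phenol on the iminium carbon and loss of dimethylamine should give the 3-iodochromone faster than iodine can add to the prenyl alkene.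

Step 8
Reactants: 11 4-(benzyloxy)phenol
Product: 12 1-(benzyloxy)-4-(methoxymethoxy)benzene
Conditions: MOMCl, i-Pr2NEt, CH2Cl2, 0 °C → rt
Reagents that add atoms: chloromethyl methyl ether, COCCl
Why: Standard MOM protection of a phenol, which also installs the directing group for the next step.

Step 9
Reactants: 12 1-(benzyloxy)-4-(methoxymethoxy)benzene
Product: 15 5-(benzyloxy)-2-(methoxymethoxy)phenol, via aryllithium 13 (not isolated), via dimethyl arylboronate 14 (not isolated)
Conditions: n-BuLi, THF, 0 °C; B(OMe)3, −78 °C → rt; then H2O2, aq NaOH, 0 °C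
Reagents that add atoms: hydrogen peroxide, OO
Why: Directed ortho-metalation next to the strongly coordinating MOM ether, borylation and oxidative C–B to C–O conversion should place the new hydroxyl ortho to the MOM ether (both such positions are equivalent).

Step 10
Reactants: 15 5-(benzyloxy)-2-(methoxymethoxy)phenol
Product: 16 4-(benzyloxy)-1-(methoxymethoxy)-2-(2-methylbut-3-yn-2-yloxy)benzene
Conditions: 3-chloro-3-methylbut-1-yne, K2CO3, KI, CuI (cat.), acetone, 60 °C
Reagents that add atoms: 3-chloro-3-methylbut-1-yne, CC(C)(Cl)C#C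
Why: Copper-assisted O-alkylation of a phenoxide with a tertiary propargylic chloride, the standard entry to aryl 1,1-dimethylpropargyl ethers.

Step 11
Reactants: 16 4-(benzyloxy)-1-(methoxymethoxy)-2-(2-methylbut-3-yn-2-yloxy)benzene
Product: 17 5-(benzyloxy)-8-(methoxymethoxy)-2,2-dimethyl-2H-chromene
Conditions: PhNEt2, 180 °C
Reagents that add atoms: none
Why: Aromatic propargyl Claisen rearrangement to the only free ortho carbon, followed by 1,5-hydrogen shift and oxa-6π electrocyclisation, should give the 2,2-dimethyl-2H-chromene with unambiguous regiochemistry.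

Step 12
Reactants: 17 5-(benzyloxy)-8-(methoxymethoxy)-2,2-dimethyl-2H-chromene
Product: 18 8-(methoxymethoxy)-2,2-dimethyl-3,4-dihydro-2H-chromen-5-ol
Conditions: H2 (1 atm), Pd/C, EtOAc–EtOH, rt
Reagents that add atoms: none
Why: Heterogeneous hydrogenation should saturate the chromene double bond and cleave the benzyl ether by hydrogenolysis in one operation, while the MOM ether is inert.

Step 13
Reactants: 18 8-(methoxymethoxy)-2,2-dimethyl-3,4-dihydro-2H-chromen-5-ol
Product: 19 6-bromo-8-(methoxymethoxy)-2,2-dimethyl-3,4-dihydro-2H-chromen-5-ol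
Conditions: NBS (1.0 equiv), CH2Cl2, −10 °C
Reagents that add atoms: N-bromosuccinimide, O=C1CCC(=O)N1Br
Why: Electrophilic bromination should go to C6, the position ortho to the free phenol and para to the ring oxygen, as the other free position is meta to both.

Step 14
Reactants: 19 6-bromo-8-(methoxymethoxy)-2,2-dimethyl-3,4-dihydro-2H-chromen-5-ol
Product: 20 8-(methoxymethoxy)-2,2-dimethyl-6-(4,4,5,5-tetramethyl-1,3,2-dioxaborolan-2-yl)-3,4-dihydro-2H-chromen-5-ol
Conditions: B2pin2, PdCl2(dppf), KOAc, 1,4-dioxane, 85 °C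
Reagents that add atoms: bis(pinacolato)diboron, CC1(C)OB(OC1(C)C)B1OC(C)(C)C(C)(C)O1
Why: Miyaura borylation of the aryl bromide, which tolerates the free ortho phenol under the weak acetate base.

Step 15
Reactants: 10 3-iodochromone of step 7; 20 8-(methoxymethoxy)-2,2-dimethyl-6-(4,4,5,5-tetramethyl-1,3,2-dioxaborolan-2-yl)-3,4-dihydro-2H-chromen-5-ol
Product: 21 2'-hydroxyisoflavone in which C3 of the chromone of 10 carries the 5-hydroxy-8-(methoxymethoxy)-2,2-dimethylchroman-6-yl group
Conditions: Pd(PPh3)4, Na2CO3, DME–H2O, 80 °C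
Reagents that add atoms: none
Why: Suzuki–Miyaura coupling of a 3-iodochromone with an arylboronate is the standard isoflavone synthesis and should tolerate the free 2'-phenol, the prenyl group and both MOM ethers.

Step 16
Reactants: 21 2'-hydroxyisoflavone of step 15
Product: 22 bis(methoxymethyl) ether (at O7 and O5') of the target coumaronochromone
Conditions: DDQ (1.5 equiv), 1,4-dioxane, rt → 60 °C
Reagents that add atoms: none
Why: DDQ-mediated dehydrogenative cyclisation of a 2'-hydroxyisoflavone, in which the 2'-oxygen adds to C2 and the C2–H and O–H hydrogens are removed, should close the furan ring; the MOM ethers at O7 and O5' keep the prenyl-bearing phenol and the ring B hydroquinone from being oxidised.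

Step 17
Reactants: 22 bis(methoxymethyl) ether of the target
Product: 23 target CNP0081329.0
Conditions: HCl (3 M aq), MeOH–THF, 45 °C
Reagents that add atoms: none
Why: Acid-catalysed acetal exchange with methanol should remove both aryl MOM ethers under conditions mild enough to leave the prenyl group and the two cyclic tertiary ethers intact.

Compound list
1 | 1-(2,4,6-trihydroxyphenyl)ethanone | CC(=O)c1c(O)cc(O)cc1O | starting material
2 | 1-[2,6-dihydroxy-4-(methoxymethoxy)phenyl]ethanone | CC(=O)c1c(O)cc(OCOC)cc1O | intermediate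
3 | 1-[2,6-dihydroxy-3-iodo-4-(methoxymethoxy)phenyl]ethanone | CC(=O)c1c(O)c(I)c(OCOC)cc1O | intermediate
4 | 1-[3-ethenyl-2,6-dihydroxy-4-(methoxymethoxy)phenyl]ethanone | CC(=O)c1c(O)c(C=C)c(OCOC)cc1O | intermediate
5 | 1-[3-ethenyl-4-(methoxymethoxy)-2,6-bis(2-methylbut-3-en-2-yloxy)phenyl]ethanone | CC(=O)c1c(OC(C)(C)C=C)c(C=C)c(OCOC)cc1OC(C)(C)C=C | intermediate
6 | 1-[5-(methoxymethoxy)-2,2-dimethyl-7-(2-methylbut-3-en-2-yloxy)-2H-chromen-8-yl]ethanone | CC(=O)c1c(OC(C)(C)C=C)cc(OCOC)c2C=CC(C)(C)Oc12 | intermediate
7 | 1-[7-hydroxy-5-(methoxymethoxy)-2,2-dimethyl-6-(3-methylbut-2-en-1-yl)-2H-chromen-8-yl]ethanone | CC(=O)c1c(O)c(CC=C(C)C)c(OCOC)c2C=CC(C)(C)Oc12 | intermediate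
8 | 1-[7-hydroxy-5-(methoxymethoxy)-2,2-dimethyl-6-(3-methylbut-2-en-1-yl)-3,4-dihydro-2H-chromen-8-yl]ethanone | CC(=O)c1c(O)c(CC=C(C)C)c(OCOC)c2CCC(C)(C)Oc12 | intermediate
9 | (E)-3-(dimethylamino)-1-[7-hydroxy-5-(methoxymethoxy)-2,2-dimethyl-6-(3-methylbut-2-en-1-yl)-3,4-dihydro-2H-chromen-8-yl]prop-2-en-1-one | CN(C)/C=C/C(=O)c1c(O)c(CC=C(C)C)c(OCOC)c2CCC(C)(C)Oc12 | intermediate
10 | 3-iodo-7-(methoxymethoxy)-8-(3-methylbut-2-en-1-yl)chromen-4-one with a 2,2-dimethyl-3,4-dihydro-2H-pyran ring fused at O5/C6 | CC(C)=CCc1c(OCOC)c2c(c3c(=O)c(I)coc13)OC(C)(C)CC2 | intermediate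
11 | 4-(benzyloxy)phenol | Oc1ccc(OCc2ccccc2)cc1 | starting material
12 | 1-(benzyloxy)-4-(methoxymethoxy)benzene | COCOc1ccc(OCc2ccccc2)cc1 | intermediate
13 | [5-(benzyloxy)-2-(methoxymethoxy)phenyl]lithium | COCOc1ccc(OCc2ccccc2)cc1[Li] | intermediate
14 | dimethyl [5-(benzyloxy)-2-(methoxymethoxy)phenyl]boronate | COCOc1ccc(OCc2ccccc2)cc1B(OC)OC | intermediate
15 | 5-(benzyloxy)-2-(methoxymethoxy)phenol | COCOc1ccc(OCc2ccccc2)cc1O | intermediate
16 | 4-(benzyloxy)-1-(methoxymethoxy)-2-(2-methylbut-3-yn-2-yloxy)benzene | COCOc1ccc(OCc2ccccc2)cc1OC(C)(C)C#C | intermediate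
17 | 5-(benzyloxy)-8-(methoxymethoxy)-2,2-dimethyl-2H-chromene | COCOc1ccc(OCc2ccccc2)c2C=CC(C)(C)Oc12 | intermediate
18 | 8-(methoxymethoxy)-2,2-dimethyl-3,4-dihydro-2H-chromen-5-ol | COCOc1ccc(O)c2CCC(C)(C)Oc12 | intermediate
19 | 6-bromo-8-(methoxymethoxy)-2,2-dimethyl-3,4-dihydro-2H-chromen-5-ol | COCOc1cc(Br)c(O)c2CCC(C)(C)Oc12 | intermediate
20 | 8-(methoxymethoxy)-2,2-dimethyl-6-(4,4,5,5-tetramethyl-1,3,2-dioxaborolan-2-yl)-3,4-dihydro-2H-chromen-5-ol | COCOc1cc(B3OC(C)(C)C(C)(C)O3)c(O)c2CCC(C)(C)Oc12 | intermediate
21 | 2'-hydroxyisoflavone: chromone of 10 with the 5-hydroxy-8-(methoxymethoxy)-2,2-dimethylchroman-6-yl group at C3 in place of iodine | CC(C)=CCc1c(OCOC)c2c(c3c(=O)c(coc13)-c1cc(OCOC)c3OC(C)(C)CCc3c1O)OC(C)(C)CC2 | intermediate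
22 | 7,5'-bis(methoxymethyl) ether of the target coumaronochromone | CC(C)=CCc1c(OCOC)c2c(c3c(=O)c4c(oc13)oc1c3c(c(OCOC)cc14)OC(C)(C)CC3)OC(C)(C)CC2 | intermediate
23 | CNP0081329.0: 7,5'-dihydroxy-8-(3-methylbut-2-en-1-yl)coumaronochromone with 2,2-dimethyldihydropyran rings fused at O5/C6 and at O4'/C3' | CC(C)=CCc1c(O)c2c(c3c(=O)c4c(oc13)oc1c3c(c(O)cc14)OC(C)(C)CC3)OC(C)(C)CC2 | target

Total step count: 17. Longest linear sequence: 10 steps (steps 1–7 and 15–17 from 1; the ring B branch, steps 8–14 and 15–17 from 11, is equally long).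

Steps most likely to fail

Step 4. Attack of the phenoxides on the allyl palladium cation may drift from the oxygens to the free ring carbon (C-allylation of the phloroglucinol nucleus). Reversible ionisation of the tertiary ethers may also erode the branched selectivity towards linear prenyl ethers, above all at the oxygen flanked by acetyl and vinyl. The fallback makes the tertiary C–O bonds with a hard propargylic electrophile and adjusts the oxidation level afterwards. Setting out from 4, copper-assisted O-alkylation with 3-chloro-3-methylbut-1-yne (K2CO3, KI, CuI, acetone) would give 1-[3-ethenyl-4-(methoxymethoxy)-2,6-bis(2-methylbut-3-yn-2-yloxy)phenyl]ethanone F1. Semi-hydrogenation of both alkynes over Pd/CaCO3 poisoned with lead and quinoline, stopped at two equivalents of hydrogen, would come back to the route at 5.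

Step 6. Discrimination between the chromene and prenyl double bonds may be incomplete, so that the prenyl group is partly saturated or the hindered chromene alkene is left unreduced. The fallback removes the need for selectivity by reducing the chromene before the prenyl group exists. It sets out from 6, isolated by stopping step 5 before the thermal stage. Palladium-catalysed de-allylation (Pd(PPh3)4, morpholine, THF) would give 1-[7-hydroxy-5-(methoxymethoxy)-2,2-dimethyl-2H-chromen-8-yl]ethanone F2. Hydrogenation over Pd/C would give 1-[7-hydroxy-5-(methoxymethoxy)-2,2-dimethyl-3,4-dihydro-2H-chromen-8-yl]ethanone F3. Renewed Tsuji–Trost etherification with tert-butyl 2-methylbut-3-en-2-yl carbonate would give 1-[5-(methoxymethoxy)-2,2-dimethyl-7-(2-methylbut-3-en-2-yloxy)-3,4-dihydro-2H-chromen-8-yl]ethanone F4. Claisen rearrangement of F4 in toluene at 120 °C, again to the only free ortho carbon, would come back to the route at 8.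

Step 16. The oxidant may attack elsewhere than intended: hydride abstraction at the benzylic and allylic CH2 of the prenyl group, or oxidation of the para-alkoxyphenol of ring B towards a quinone, may compete with furan closure. The fallback closes the furan without any oxidant, by addition–elimination at C2. Setting out from 8, CS2 and KOt-Bu in THF would give the 4-hydroxy-2H-chromene-2-thione analogue of 10 (no iodine, C2=S, C4–OH) F5. S-Methylation (MeI, K2CO3, acetone) would give the 2-(methylsulfanyl)chromone F6, and NIS would give the 3-iodo-2-(methylsulfanyl)chromone F7. Suzuki–Miyaura coupling of F7 with 20 would give the 2-(methylsulfanyl)-2'-hydroxyisoflavone F8. Its 2'-phenoxide (K2CO3, DMF, 80 °C) would displace methanethiolate from C2 and come back to the route at 22.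

Further compounds
F1 | step 4 | 1-[3-ethenyl-4-(methoxymethoxy)-2,6-bis(2-methylbut-3-yn-2-yloxy)phenyl]ethanone | CC(=O)c1c(OC(C)(C)C#C)c(C=C)c(OCOC)cc1OC(C)(C)C#C
F2 | step 6 | 1-[7-hydroxy-5-(methoxymethoxy)-2,2-dimethyl-2H-chromen-8-yl]ethanone | CC(=O)c1c(O)cc(OCOC)c2C=CC(C)(C)Oc12
F3 | step 6 | 1-[7-hydroxy-5-(methoxymethoxy)-2,2-dimethyl-3,4-dihydro-2H-chromen-8-yl]ethanone | CC(=O)c1c(O)cc(OCOC)c2CCC(C)(C)Oc12
F4 | step 6 | 1-[5-(methoxymethoxy)-2,2-dimethyl-7-(2-methylbut-3-en-2-yloxy)-3,4-dihydro-2H-chromen-8-yl]ethanone | CC(=O)c1c(OC(C)(C)C=C)cc(OCOC)c2CCC(C)(C)Oc12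
F5 | step 16 | 4-hydroxy-7-(methoxymethoxy)-8-(3-methylbut-2-en-1-yl)-2H-chromene-2-thione with the 2,2-dimethyldihydropyran ring fused at O5/C6 | CC(C)=CCc1c(OCOC)c2c(c3c(O)cc(=S)oc13)OC(C)(C)CC2
F6 | step 16 | 7-(methoxymethoxy)-2-(methylsulfanyl)-8-(3-methylbut-2-en-1-yl)chromen-4-one with the 2,2-dimethyldihydropyran ring fused at O5/C6 | CC(C)=CCc1c(OCOC)c2c(c3c(=O)cc(SC)oc13)OC(C)(C)CC2
F7 | step 16 | 3-iodo-7-(methoxymethoxy)-2-(methylsulfanyl)-8-(3-methylbut-2-en-1-yl)chromen-4-one with the 2,2-dimethyldihydropyran ring fused at O5/C6 | CC(C)=CCc1c(OCOC)c2c(c3c(=O)c(I)c(SC)oc13)OC(C)(C)CC2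
F8 | step 16 | 2-(methylsulfanyl) analogue of 2'-hydroxyisoflavone 21 | CC(C)=CCc1c(OCOC)c2c(c3c(=O)c(c(SC)oc13)-c1cc(OCOC)c3OC(C)(C)CCc3c1O)OC(C)(C)CC2
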